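All runs are simulated on assumed constants; scatter was added.

Percent of the Z charged was the unit I counted in, and in it the earlier runs held a warning: at 120 min the dusk run stood at 61.7%, the noon run at 50.4% and the dawn run at 36.6%. On the list of suspects Z gives G, J with G gives Q, two G give L, and Z with Q gives E, a competitive-consecutive scheme. I read the falling yield as a sign that Z eats Q.

| setting | dusk | noon | dawn | Sunday's | Tuesday's | Saturday's | Wednesday's |
|---|---|---|---|---|---|---|---|
| Z | 0.10 M | 0.14 M | 0.22 M | 0.10 M (fed, over 80 min) | 0.10 M | 0.10 M | 0.10 M (in portions, 4, over 80 min) |
| J | 0.13 M | 0.13 M | 0.13 M | 0.130 M | 0.130 M (fed, over 80 min) | 0.130 M | 0.130 M |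
| remark | run made earlier | run made earlier | run made earlier | all else is in the flask from the start; the feed brings no volume worth counting | all else is in the flask from the start; the feed brings no volume worth counting | everything together at the start | first portion at the start, last at 80 min |
| time |  |  |  | 3.0 h | 3.0 h | 3.0 h | 3.0 h |

- dusk (time / h: Q / %): 0.417: 22.3; 1.00: 46.2; 2.00: 61.7; 3.00: 65.2
- noon (time / min: Q / %): 8.00: 3.2; 20.0: 13.4; 50.0: 34.9; 120: 50.4
- dawn (time / min: Q / %): 15.0: 8.8; 40.0: 20.4; 80.0: 31.0; 120: 36.6

(each reading ± 1 percentage point)

- percent here means Z units held: one L or E counts as two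
- on the list of suspects stand: Z -> G; J + G -> Q; 2 G -> L; Z + Q -> E

1. which flask leads in amount of Q, in percent of the Z charged ("all alike" within 1.5 percentage points) (Sunday's / Tuesday's / Saturday's / Wednesday's / all alike)
2. how much Q is there at the end, in percent of the Z charged: Sunday's
3. how much Q is there at the end, in percent of the Z charged: Tuesday's
4. how much Q is there at the end, in percent of the Z charged: Saturday's
5. how much Q is there at the end, in percent of the Z charged: Wednesday's

1. I turned the question round. I reckoned that for Sunday's or Wednesday's to lead, late Z had to meet less Q than Z charged at once did, and I took that to ask that its arrival be over before Q had risen.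

2. The dusk run has Saturday's recipe, so it gave me the clock. Between its first two readings I interpolated the time to reach half of its Q at 3.00 h. This making time, 40.1 min, is read off readings that each carry a scatter of 1 percentage point.

3. I called the dosing time of Z divided by the making time the overlap ratio. It came to 2.00, so the feed ran twice the making time, where the turned question wanted it over before Q had risen. The feed of 80 min outlasted the making time, so late Z was due to land among standing Q.

4. I therefore put Saturday's near 65.2%, and Sunday's and Wednesday's below it. I put Tuesday's above it: with J fed over 80 min, I expected Q to come later.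

The forecast named Tuesday's, with 62.5% for Sunday's, 69% for Tuesday's, 65.5% for Saturday's and 62.5% for Wednesday's. Its ground for Tuesday's was: “Feeding J holds material as G while Z burns away”.

The flasks gave 51.7% for Sunday's, 69.2% for Tuesday's, 65.3% for Saturday's and 49.2% for Wednesday's, so Tuesday's led. Sunday's and Wednesday's fell below the forecast's low ends of 57% and 57%.

    Z → G (k = 0.00120 s⁻¹)
    J + G → Q (k = 0.00440 L mol⁻¹ s⁻¹)
    2 G → L (k = 5.50 × 10⁻⁴ L mol⁻¹ s⁻¹)
    Z + Q → E (k = 0.0210 L mol⁻¹ s⁻¹)

Wednesday's, with its overlap ratio of 2.00, ended with Q at 49.2% and E at 41.2%. Its neighbour is the same flask with 0.52 M of J, a factor of 4.00 on the charge. I took the making time as shorter by up to that factor, which put the overlap ratio above 2.00 and as high as 7.98, and that pointed to more E and less Q. At 3.00 h that neighbour held Q at 44.9%, below Wednesday's, and E at 54.9%.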